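Plan
- Retrosynthesis: the three silyl groups are removed and the Z-alkene is traced back to an alkyne. The C2–C3 bond of ring C is then cut and the two pieces are re-joined through oxygen as an enol acetal, a 2-aryl-4-methylidene-4H-1,3-benzodioxine. From there the aryl–alkyne bond, the methylidene carbon (the future C3) and the two acetal C–O bonds at C2 are cut. This leaves 2,4,6-trihydroxybenzoic acid and a ring B benzaldehyde, which is cut at its aryl–prenyl bond.
- Enabling feature: O1 (on C8a) and C4 (on C4a) are ortho on ring A, so the O1–C2 bond can be stored in a salicylate-type acetal whose second oxygen later becomes the C4 ketone oxygen. C2 carries ring B, which stabilises the O1=C2 oxocarbenium ion. The two ortho hydroxyls of ring A are equivalent, so acetal formation needs no regiocontrol.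
- Forward order: ring B aldehyde (steps 1–3), acetal with the ring A acid (temporary 1,3-dioxine ring), silyl protection, methylenation (brings in C3), Sonogashira coupling, catalytic asymmetric [1,3] O-to-C rearrangement that closes ring C as the last ring, Lindlar reduction, desilylation.
- Stereochemistry: C2 is set in the rearrangement by a chiral Brønsted acid whose anion pairs with the planar oxocarbenium ion; the racemic acetal centre is erased on ionisation, so the step is enantioconvergent. The Z-alkene comes from syn semi-hydrogenation of the alkyne, which is kept as the alkyne through all acidic steps.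

Key step: step 8

Assumption: the sense of induction of the chiral acid in step 8 cannot be derived from precedent; the catalyst enantiomer that delivers (2S) is fixed in a first screen, and the route is written for it.

Step 1
Reactants: 1 3-bromo-4-hydroxybenzaldehyde
Product: 2 3-bromo-4-hydroxy-5-iodobenzaldehyde
Conditions: NIS, AcOH, rt
Reagents that add atoms: N-iodosuccinimide, O=C1CCC(=O)N1I
Why: Electrophilic aromatic iodination of the phenol should occur at the only free position ortho to the hydroxyl group, the para position being blocked by the formyl group.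

Step 2
Reactants: 2 3-bromo-4-hydroxy-5-iodobenzaldehyde
Product: 3 3-bromo-5-iodo-4-methoxybenzaldehyde
Conditions: MeI, K2CO3, DMF, rt
Reagents that add atoms: iodomethane, CI
Why: Williamson O-methylation of the acidic di-ortho-halophenol fixes the 4'-methoxy group of ring B before any palladium chemistry.

Step 3
Reactants: 3 3-bromo-5-iodo-4-methoxybenzaldehyde
Product: 4 3-bromo-4-methoxy-5-(3-methylbut-2-en-1-yl)benzaldehyde
Conditions: tributyl(3-methylbut-2-en-1-yl)stannane, Pd(PPh3)4 (5 mol%), DMF, 80 °C
Reagents that add atoms: tributyl(3-methylbut-2-en-1-yl)stannane, CC(C)=CC[Sn](CCCC)(CCCC)CCCC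
Why: Stille coupling, in which zerovalent palladium should insert into the C–I bond much faster than into the C–Br bond and the prenyl group is transferred through its primary terminus, so that the bromide is kept for the later alkynylation.

Step 4
Reactants: 5 2,4,6-trihydroxybenzoic acid (dried); 4 3-bromo-4-methoxy-5-(3-methylbut-2-en-1-yl)benzaldehyde
Product: 8 2-[3-bromo-4-methoxy-5-(3-methylbut-2-en-1-yl)phenyl]-5,7-dihydroxy-4H-1,3-benzodioxin-4-one (racemic), via tetrakis(trimethylsilyl) derivative 6 (not isolated), via bis(trimethylsilyl) benzodioxinone 7 (not isolated)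
Conditions: TMSCl, Et3N, CH2Cl2, 0 °C to rt, filter; then 4, TMSOTf (10 mol%), CH2Cl2, −78 to −30 °C, pyridine quench; then 1 M aq. citric acid, THF, rt
Reagents that add atoms: none
Why: Noyori-type silyl-transfer acetalisation, in which under TMSOTf catalysis the silyl ester and one of the two equivalent ortho silyl ethers of 6 condense with the aldehyde, with loss of hexamethyldisiloxane, to the 4H-1,3-benzodioxin-4-one, a temporary ring that joins the two halves through the future O1–C2 bond and is formed racemic at the acetal carbon because that centre is erased in step 8, the remaining aryl silyl ethers being hydrolysed on work-up.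

Step 5
Reactants: 8 2-[3-bromo-4-methoxy-5-(3-methylbut-2-en-1-yl)phenyl]-5,7-dihydroxy-4H-1,3-benzodioxin-4-one
Product: 9 2-[3-bromo-4-methoxy-5-(3-methylbut-2-en-1-yl)phenyl]-5,7-bis(tert-butyldimethylsilyloxy)-4H-1,3-benzodioxin-4-one (racemic)
Conditions: TBSCl, imidazole, DMAP (cat.), DMF, rt to 40 °C
Reagents that add atoms: tert-butyldimethylsilyl chloride, CC(C)(C)[Si](C)(C)Cl
Why: Silyl ether formation protects both phenols against Cp2TiMe2 and the acid catalyst of the following steps and can be undone at the end under buffered fluoride conditions.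

Step 6
Reactants: 9 2-[3-bromo-4-methoxy-5-(3-methylbut-2-en-1-yl)phenyl]-5,7-bis(tert-butyldimethylsilyloxy)-4H-1,3-benzodioxin-4-one
Product: 10 2-[3-bromo-4-methoxy-5-(3-methylbut-2-en-1-yl)phenyl]-5,7-bis(tert-butyldimethylsilyloxy)-4-methylidene-4H-1,3-benzodioxine (racemic)
Conditions: Cp2TiMe2 (2.5 equiv), toluene, 65 °C, dark; filtration through basic alumina
Reagents that add atoms: Cp2TiMe2 (dimethyltitanocene), [CH3-].[CH3-].[CH-]1C=CC=C1.[CH-]1C=CC=C1.[Ti+4]
Why: Petasis methylenation, in which Cp2Ti=CH2 formed thermally from Cp2TiMe2 should convert the lactone carbonyl into the exocyclic enol ether through an oxatitanacyclobutane, with no free tetrahedral alkoxide that could open the acetal, as established for 1,3-dioxan-4-ones.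

Step 7
Reactants: 10 2-[3-bromo-4-methoxy-5-(3-methylbut-2-en-1-yl)phenyl]-5,7-bis(tert-butyldimethylsilyloxy)-4-methylidene-4H-1,3-benzodioxine
Product: 11 5,7-bis(tert-butyldimethylsilyloxy)-2-{4-methoxy-3-(3-methylbut-2-en-1-yl)-5-[3-methyl-3-(trimethylsilyloxy)but-1-yn-1-yl]phenyl}-4-methylidene-4H-1,3-benzodioxine (racemic)
Conditions: 2-methyl-2-(trimethylsilyloxy)but-3-yne, Pd(PhCN)2Cl2 (3 mol%), P(t-Bu)3 (6 mol%), CuI (2 mol%), HN(i-Pr)2, dioxane, rt
Reagents that add atoms: 2-methyl-2-(trimethylsilyloxy)but-3-yne, C#CC(C)(C)O[Si](C)(C)C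
Why: Sonogashira coupling of the electron-rich aryl bromide at room temperature under basic conditions, to which the enol acetal is inert, installs the masked side chain before the base-sensitive C2 stereocentre exists.

Step 8
Reactants: 11 5,7-bis(tert-butyldimethylsilyloxy)-2-{4-methoxy-3-(3-methylbut-2-en-1-yl)-5-[3-methyl-3-(trimethylsilyloxy)but-1-yn-1-yl]phenyl}-4-methylidene-4H-1,3-benzodioxine
Product: 13 (2S)-5,7-bis(tert-butyldimethylsilyloxy)-2-{4-methoxy-3-(3-methylbut-2-en-1-yl)-5-[3-methyl-3-(trimethylsilyloxy)but-1-yn-1-yl]phenyl}-2,3-dihydro-4H-chromen-4-one, via oxocarbenium–enol ion pair 12 (not isolated)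
Conditions: 3,3'-bis(2,4,6-triisopropylphenyl)-1,1'-binaphthyl-2,2'-diyl N-triflylphosphoramide (5 mol%; enantiomer chosen to give (2S)-13), 5 Å MS, toluene, −40 °C; Et3N quench
Reagents that add atoms: none
Why: Proposed new method: the chiral acid protonates the enol-ether oxygen of the acetal (protonation at the methylidene carbon converges on the same species), the bond from C2 to that oxygen ionises to the ring-B-stabilised aryloxocarbenium ion O1=C2, which is paired with the chiral phosphoramidate that also hydrogen-bonds the freed enol (12), and the enol carbon C3 then attacks C2 irreversibly, so that an acetal C–O bond is exchanged for the C2–C3 bond in a [1,3] O-to-C shift. The closest known reaction types are the Petasis–Ferrier rearrangement of 4-methylidene-1,3-dioxanes to tetrahydropyran-4-ones with Me2AlCl and the chiral-phosphoric-acid-catalysed aza-Petasis–Ferrier rearrangement of hemiaminal vinyl ethers; neither has been shown on a benzo-fused O,O-enol acetal with enantiocontrol. Ring C closes by a 6-(enolendo)-endo-trig attack of C3 on the oxocarbenium carbon. The new stereocentre C2 is controlled by the catalyst alone, because the planar, achiral cation is attacked on the face left open inside the hydrogen-bonded contact ion pair, while the racemic acetal centre of 11 is erased on ionisation. The step needs C-attack to win over return through oxygen, hydrolysis and arene alkylation: return through oxygen only regenerates 11, the tether through C8a–C4a leaves C3 as the only carbon nucleophile within reach of C2, molecular sieves exclude water, and the low temperature and catalytic amount of acid should leave the prenyl group, the alkyne and the silyl ethers untouched.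

Step 9
Reactants: 13 (2S)-5,7-bis(tert-butyldimethylsilyloxy)-2-{4-methoxy-3-(3-methylbut-2-en-1-yl)-5-[3-methyl-3-(trimethylsilyloxy)but-1-yn-1-yl]phenyl}-2,3-dihydro-4H-chromen-4-one
Product: 14 (2S)-5,7-bis(tert-butyldimethylsilyloxy)-2-{4-methoxy-3-(3-methylbut-2-en-1-yl)-5-[(1Z)-3-methyl-3-(trimethylsilyloxy)but-1-en-1-yl]phenyl}-2,3-dihydro-4H-chromen-4-one
Conditions: H2 (1 atm), Pd/CaCO3 poisoned with Pb(OAc)2 (Lindlar catalyst), quinoline, EtOAc, rt
Reagents that add atoms: none
Why: Lindlar semi-hydrogenation delivers both hydrogens to the same face of the alkyne and so should give the (Z)-alkene, while the poisoned catalyst leaves the trisubstituted prenyl alkene, the aryl ketone and the benzylic C2–O1 bond alone.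

Step 10
Reactants: 14 (2S)-5,7-bis(tert-butyldimethylsilyloxy)-2-{4-methoxy-3-(3-methylbut-2-en-1-yl)-5-[(1Z)-3-methyl-3-(trimethylsilyloxy)but-1-en-1-yl]phenyl}-2,3-dihydro-4H-chromen-4-one
Product: 15 (2S)-5,7-dihydroxy-2-{3-[(1Z)-3-hydroxy-3-methylbut-1-en-1-yl]-4-methoxy-5-(3-methylbut-2-en-1-yl)phenyl}-2,3-dihydro-4H-chromen-4-one (CNP0223123.2)
Conditions: TBAF, AcOH (1:1), THF, 0 °C
Reagents that add atoms: none
Why: Fluoride-mediated desilylation buffered with acetic acid should remove the two aryl TBS ethers and the tertiary TMS ether without the basic conditions that would open ring C and racemise C2 or the acidic conditions that would ionise the tertiary allylic alcohol.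

Compound list

1 | 3-bromo-4-hydroxybenzaldehyde | O=Cc1ccc(O)c(Br)c1 | starting material
2 | 3-bromo-4-hydroxy-5-iodobenzaldehyde | O=Cc1cc(I)c(O)c(Br)c1 | intermediate
3 | 3-bromo-5-iodo-4-methoxybenzaldehyde | COc1c(Br)cc(C=O)cc1I | intermediate
4 | 3-bromo-4-methoxy-5-(3-methylbut-2-en-1-yl)benzaldehyde | COc1c(Br)cc(C=O)cc1CC=C(C)C | intermediate
5 | 2,4,6-trihydroxybenzoic acid | OC(=O)c1c(O)cc(O)cc1O | starting material
6 | trimethylsilyl 2,4,6-tris(trimethylsilyloxy)benzoate | C[Si](C)(C)OC(=O)c1c(O[Si](C)(C)C)cc(O[Si](C)(C)C)cc1O[Si](C)(C)C | intermediate (not isolated)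
7 | 2-[3-bromo-4-methoxy-5-(3-methylbut-2-en-1-yl)phenyl]-5,7-bis(trimethylsilyloxy)-4H-1,3-benzodioxin-4-one (racemic) | COc1c(Br)cc(C2OC(=O)c3c(O[Si](C)(C)C)cc(O[Si](C)(C)C)cc3O2)cc1CC=C(C)C | intermediate (not isolated)
8 | 2-[3-bromo-4-methoxy-5-(3-methylbut-2-en-1-yl)phenyl]-5,7-dihydroxy-4H-1,3-benzodioxin-4-one (racemic) | COc1c(Br)cc(C2OC(=O)c3c(O)cc(O)cc3O2)cc1CC=C(C)C | intermediate
9 | 2-[3-bromo-4-methoxy-5-(3-methylbut-2-en-1-yl)phenyl]-5,7-bis(tert-butyldimethylsilyloxy)-4H-1,3-benzodioxin-4-one (racemic) | COc1c(Br)cc(C2OC(=O)c3c(O[Si](C)(C)C(C)(C)C)cc(O[Si](C)(C)C(C)(C)C)cc3O2)cc1CC=C(C)C | intermediate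
10 | 2-[3-bromo-4-methoxy-5-(3-methylbut-2-en-1-yl)phenyl]-5,7-bis(tert-butyldimethylsilyloxy)-4-methylidene-4H-1,3-benzodioxine (racemic) | COc1c(Br)cc(C2OC(=C)c3c(O[Si](C)(C)C(C)(C)C)cc(O[Si](C)(C)C(C)(C)C)cc3O2)cc1CC=C(C)C | intermediate
11 | 5,7-bis(tert-butyldimethylsilyloxy)-2-{4-methoxy-3-(3-methylbut-2-en-1-yl)-5-[3-methyl-3-(trimethylsilyloxy)but-1-yn-1-yl]phenyl}-4-methylidene-4H-1,3-benzodioxine (racemic) | COc1c(C#CC(C)(C)O[Si](C)(C)C)cc(C2OC(=C)c3c(O[Si](C)(C)C(C)(C)C)cc(O[Si](C)(C)C(C)(C)C)cc3O2)cc1CC=C(C)C | intermediate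
12 | ring-opened aryloxocarbenium ion carrying the ortho 1-hydroxyvinyl (enol) group, paired with the chiral phosphoramidate (cation shown) | COc1c(C#CC(C)(C)O[Si](C)(C)C)cc(C=[O+]c2cc(O[Si](C)(C)C(C)(C)C)cc(O[Si](C)(C)C(C)(C)C)c2C(O)=C)cc1CC=C(C)C | intermediate (not isolated)
13 | (2S)-5,7-bis(tert-butyldimethylsilyloxy)-2-{4-methoxy-3-(3-methylbut-2-en-1-yl)-5-[3-methyl-3-(trimethylsilyloxy)but-1-yn-1-yl]phenyl}-2,3-dihydro-4H-chromen-4-one | COc1c(C#CC(C)(C)O[Si](C)(C)C)cc([C@@H]2CC(=O)c3c(O[Si](C)(C)C(C)(C)C)cc(O[Si](C)(C)C(C)(C)C)cc3O2)cc1CC=C(C)C | intermediate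
14 | (2S)-5,7-bis(tert-butyldimethylsilyloxy)-2-{4-methoxy-3-(3-methylbut-2-en-1-yl)-5-[(1Z)-3-methyl-3-(trimethylsilyloxy)but-1-en-1-yl]phenyl}-2,3-dihydro-4H-chromen-4-one | COc1c(/C=C\C(C)(C)O[Si](C)(C)C)cc([C@@H]2CC(=O)c3c(O[Si](C)(C)C(C)(C)C)cc(O[Si](C)(C)C(C)(C)C)cc3O2)cc1CC=C(C)C | intermediate
15 | (2S)-5,7-dihydroxy-2-{3-[(1Z)-3-hydroxy-3-methylbut-1-en-1-yl]-4-methoxy-5-(3-methylbut-2-en-1-yl)phenyl}-2,3-dihydro-4H-chromen-4-one | COc1c(/C=C\C(C)(C)O)cc([C@@H]2CC(=O)c3c(O)cc(O)cc3O2)cc1CC=C(C)C | target

Totals and risks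

Total step count: 10. Longest linear sequence: 10 steps (1 to 15; acid 5 enters at step 4).

The three steps most likely to fail:

Risk 1, step 8 (the step that goes beyond known chemistry). Facial discrimination in the ion-pair recombination may be poor, or the ionised acetal may be diverted into hydrolysis or stall as a covalent adduct with the catalyst. The fallback for step 8 uses known chemistry, sets out from 11 and comes back to the route at 13. The established achiral Petasis–Ferrier conditions (Me2AlCl, CH2Cl2, −78 °C) should convert 11 into racemic 5,7-bis(tert-butyldimethylsilyloxy)-2-{4-methoxy-3-(3-methylbut-2-en-1-yl)-5-[3-methyl-3-(trimethylsilyloxy)but-1-yn-1-yl]phenyl}-2,3-dihydro-4H-chromen-4-one F1 by the same O-to-C shift without enantiocontrol. A Noyori-type asymmetric transfer hydrogenation of F1 run as a kinetic resolution (RuCl(p-cymene)[(R,R)-TsDPEN], HCO2H/Et3N, EtOAc, rt) is then expected to reduce the (2R)-ketone to the 2,4-cis alcohol (2R,4R)-5,7-bis(tert-butyldimethylsilyloxy)-2-{4-methoxy-3-(3-methylbut-2-en-1-yl)-5-[3-methyl-3-(trimethylsilyloxy)but-1-yn-1-yl]phenyl}-3,4-dihydro-2H-chromen-4-ol F2 and to leave the (2S)-ketone untouched. After chromatographic removal of F2 the unreacted (2S)-ketone is 13, where the route is rejoined; the mirror-image ruthenium complex is used if the (2S)-ketone proves to be the faster-reacting enantiomer.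

Risk 2, step 6. Carbene transfer to the hindered, electron-rich lactone carbonyl may be slow, and the acid-labile enol acetal may be lost on isolation. The fallback for step 6 sets out from 4, abandons the acetal strategy and comes back to the route at 13. Sonogashira coupling of 4 with 2-methyl-2-(trimethylsilyloxy)but-3-yne (Pd(PhCN)2Cl2, P(t-Bu)3, CuI, HN(i-Pr)2, dioxane, rt) should give 4-methoxy-3-(3-methylbut-2-en-1-yl)-5-[3-methyl-3-(trimethylsilyloxy)but-1-yn-1-yl]benzaldehyde F3 by replacement of the bromide. Commercial 2',4',6'-trihydroxyacetophenone is silylated at its two more accessible hydroxyls (TBSCl, imidazole, CH2Cl2, 0 °C) to 1-[2-hydroxy-4,6-bis(tert-butyldimethylsilyloxy)phenyl]ethanone F4 , whose remaining hydroxyl is hydrogen-bonded to the ketone. Amine-mediated aldol condensation and oxa-Michael closure of F3 and F4 (pyrrolidine, MeCN, 40 °C) should close ring C through the O1–C2 bond and give the racemic chromanone F1 directly. The kinetic resolution by asymmetric transfer hydrogenation (RuCl(p-cymene)[(R,R)-TsDPEN], HCO2H/Et3N, EtOAc, rt) then removes the (2R)-enantiomer as the alcohol F2 and leaves 13.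

Risk 3, step 7. CuI or Pd(PhCN)2Cl2 may act as Lewis acids and trigger premature racemic rearrangement or hydrolysis of the enol acetal, or the arylpalladium intermediate may be captured by the methylidene group in a Heck-type reaction. The fallback for step 7 sets out from 10, changes the order of events and comes back to the route at 13. The catalytic asymmetric rearrangement (the appropriate enantiomer of the same chiral N-triflylphosphoramide, 5 Å MS, toluene, −40 °C) is run on the bromide 10 and should give (2S)-2-[3-bromo-4-methoxy-5-(3-methylbut-2-en-1-yl)phenyl]-5,7-bis(tert-butyldimethylsilyloxy)-2,3-dihydro-4H-chromen-4-one F5 by the same ion-pair pathway. The alkyne is then coupled to the robust ketone F5 under the same room-temperature Sonogashira conditions, kept short to limit base-induced opening of ring C, and this gives 13.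

Further compounds

F1 | step 8 | racemic 5,7-bis(tert-butyldimethylsilyloxy)-2-{4-methoxy-3-(3-methylbut-2-en-1-yl)-5-[3-methyl-3-(trimethylsilyloxy)but-1-yn-1-yl]phenyl}-2,3-dihydro-4H-chromen-4-one | COc1c(C#CC(C)(C)O[Si](C)(C)C)cc(C2CC(=O)c3c(O[Si](C)(C)C(C)(C)C)cc(O[Si](C)(C)C(C)(C)C)cc3O2)cc1CC=C(C)C
F2 | step 8 | (2R,4R)-5,7-bis(tert-butyldimethylsilyloxy)-2-{4-methoxy-3-(3-methylbut-2-en-1-yl)-5-[3-methyl-3-(trimethylsilyloxy)but-1-yn-1-yl]phenyl}-3,4-dihydro-2H-chromen-4-ol (2,4-cis) | COc1c(C#CC(C)(C)O[Si](C)(C)C)cc([C@H]2C[C@@H](O)c3c(O[Si](C)(C)C(C)(C)C)cc(O[Si](C)(C)C(C)(C)C)cc3O2)cc1CC=C(C)C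
F3 | step 6 | 4-methoxy-3-(3-methylbut-2-en-1-yl)-5-[3-methyl-3-(trimethylsilyloxy)but-1-yn-1-yl]benzaldehyde | COc1c(C#CC(C)(C)O[Si](C)(C)C)cc(C=O)cc1CC=C(C)C
F4 | step 6 | 1-[2-hydroxy-4,6-bis(tert-butyldimethylsilyloxy)phenyl]ethanone | CC(=O)c1c(O)cc(O[Si](C)(C)C(C)(C)C)cc1O[Si](C)(C)C(C)(C)C
F5 | step 7 | (2S)-2-[3-bromo-4-methoxy-5-(3-methylbut-2-en-1-yl)phenyl]-5,7-bis(tert-butyldimethylsilyloxy)-2,3-dihydro-4H-chromen-4-one | COc1c(Br)cc([C@@H]2CC(=O)c3c(O[Si](C)(C)C(C)(C)C)cc(O[Si](C)(C)C(C)(C)C)cc3O2)cc1CC=C(C)C
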